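## Structural features

The target is a flavone: a 4H-chromen-4-one (benzo ring A fused through C4a–C8a to the 4-pyranone ring C) that carries a 3,4-dihydroxyphenyl ring B on C2 through the C2–C1' bond. It has no stereocenter and no chain, so the whole problem is regiochemical. Ring A is a hexasubstituted benzene: C5, C6, C7 and C8 each carry a methoxy group, C8a carries the ring oxygen O1 and C4a carries the C4 carbonyl, so five of its six carbons are oxygenated and no ring C–H is left to accept or direct a substitution. The fragile groups are the free catechol of ring B (acidic, nucleophilic, easily oxidised to the ortho-quinone), the C5 methoxy group peri to the C4 carbonyl (removed selectively by chelating Lewis acids) and the C2=C3 enone bond (open to conjugate addition and reduction). The real difficulty is ring A: classical routes must first build a pentaoxygenated acetophenone by stepwise oxidation of a simpler arene before any flavone chemistry starts. The key step exploits two facts: C5, C6, C7 and C8 are four contiguous oxygen-bearing carbons, which is the carbon–oxygen pattern of squaric acid, and C4a=C8a can be the C5=C6 double bond of a pre-formed monocyclic 4-pyranone that already carries ring B. In one sentence, ring A is grown onto a 2-aryl-4-pyranone by thermal 4π ring opening and 6π electrocyclization of a squarate-derived 4-(4-oxopyran-2-yl)cyclobutenone, which closes the C5–C4a bond.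

## Logic of the disconnections

15 to 14. The two benzyl–oxygen bonds on ring B are cut. The free catechol would quench the organolithium of step 3, be methylated in step 5 and oxidise in air, so it is unmasked last. The demand is a cleavage that leaves four aryl–OCH3 bonds (the chelated C5 one above all) and the C2=C3 bond intact, which points to hydrogenolysis and away from Lewis acids.

14 to 13. The O–CH3 bond at C5 is cut. The C5 oxygen is the one that the key step delivers as a free phenol (it is the former ketene oxygen), so it is the only A-ring oxygen that must be methylated separately. The forward step must methylate a hydrogen-bonded phenol flanked by a methoxy group.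

13 to 10 (key disconnection). The C5–C4a bond of ring A is cut (retro-6π), and C5 is then reconnected to C8 (retro-4π) to give a four-membered ring. The hexasubstituted benzene is replaced by a cyclobutenone joined by one single bond to a simple pyranone. Every substituent of ring A is already encoded in the connectivity of 10, so no regiochemical decision remains. The forward step needs inward rotation of the pyranonyl group on ring opening and closure onto the pyranone carbon next to the point of attachment.

10 to 6 and 7. The C8–C8a bond (carbinol carbon to the pyranone carbon next to the ring oxygen) and the O–CH3 bond on the carbinol oxygen are cut. This reveals 7, in which both carbonyl groups are equivalent, and a carbanion at the only C–H of 6 that is alpha to the ring oxygen. The union is convergent and joins two fragments of similar size. The forward step needs regioselective metalation of 6, a carbanion that survives until it is trapped, monoaddition to 7 and chemoselective O-methylation of the alkoxide.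

6 to 2 and 3. The pyranone C2–C3 bond (acyl carbon to the methyl carbon of 3) and the O1–C6 bond (enol oxygen to the methoxy-bearing carbon of 3) are cut. The heterocycle falls apart into a benzoic acid derivative and a four-carbon enone. The forward step needs C- rather than O-acylation of a kinetic enolate.

2 to 1. The C–Cl bond is cut; this is plain activation of a commercial acid.

## Other disconnections considered

Alternative 1: the first route to come to mind cuts C2–C3 and O1–C2 of ring C. The acetophenone 1-(2-hydroxy-3,4,5,6-tetramethoxyphenyl)ethan-1-one A1 would be O-aroylated with 2. A Baker–Venkataraman O-to-C acyl shift would give the diketone 1-[3,4-bis(benzyloxy)phenyl]-3-(2-hydroxy-3,4,5,6-tetramethoxyphenyl)propane-1,3-dione A2, and acid cyclodehydration of A2 would give 14. This forms only the easy heterocycle. The whole difficulty is moved into A1, whose pentaoxygenated, fully substituted ring must be made by a sequence of ring oxidations, methylations and an acylation. The chosen plan instead builds that ring with all six substituents in one step from a commercial C4 unit.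

Alternative 2: cut C4–C4a and O1–C2. A carbonylative Sonogashira coupling (PdCl2(PPh3)2, CuI, CO) of 2-iodo-3,4,5,6-tetramethoxyphenol A3 with 1,2-bis(benzyloxy)-4-ethynylbenzene A4 would give the ynone 3-[3,4-bis(benzyloxy)phenyl]-1-(2-hydroxy-3,4,5,6-tetramethoxyphenyl)prop-2-yn-1-one A5. A 6-endo-dig oxa-Michael closure of A5 would then give 14. The alkyne A4 is simple, but A3 needs the same pentaoxygenated arene plus an iodination. Oxidative addition into a di-ortho-substituted, very electron-rich aryl iodide such as A3 should be slow, and 5-exo-dig closure of A5 competes with the 6-endo mode. The route is convergent but removes none of the ring A problem.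

Alternative 3: a biomimetic folding of a masked polyketide. The thioester S-ethyl (E)-9-[3,4-bis(benzyloxy)phenyl]-3,5,7-trioxonon-8-enethioate A6 would undergo an intramolecular Claisen condensation and aromatise to the chalcone (E)-3-[3,4-bis(benzyloxy)phenyl]-1-(2,4,6-trihydroxyphenyl)prop-2-en-1-one A7. Oxa-Michael closure of A7 and dehydrogenation would give 2-[3,4-bis(benzyloxy)phenyl]-5,7-dihydroxy-4H-chromen-4-one A8. The folding of A6 places oxygen only on alternate ring carbons (C5, C7, C8a), as the ring of A7 shows. The oxygens at C6 and C8 would then need two separate C–H hydroxylations of A8 (persulfate-type oxidations with weak regiocontrol), followed by selective methylation. The structure therefore argues against this idea, whereas a squarate supplies four contiguous oxygenated carbons directly.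

Key step: step 4

Remark: the target is achiral. The only stereocenter on the route (C4 of 10, formed as a racemate) is destroyed in step 4. Compounds 1, 3 and 7 are taken as commercial.

## Steps

Step 1
Reactants: 1 3,4-bis(benzyloxy)benzoic acid
Product: 2 3,4-bis(benzyloxy)benzoyl chloride
Conditions: (COCl)2, cat. DMF, CH2Cl2, 0 °C to rt; concentrate
Reagents that add atoms: oxalyl chloride, ClC(=O)C(=O)Cl
Why: Acid chloride formation through the Vilsmeier-type chloroiminium from oxalyl chloride and DMF; the benzyl ethers are inert under these mild conditions.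

Step 2
Reactants: 2 3,4-bis(benzyloxy)benzoyl chloride; 3 (E)-4-methoxybut-3-en-2-one
Product: 6 2-[3,4-bis(benzyloxy)phenyl]-4H-pyran-4-one, via lithium dienolate 4 (not isolated), via acyclic diketone 5 (not isolated)
Conditions: 3, LiN(SiMe3)2 (2 equiv each), THF, −78 °C; then 2, −78 to 0 °C; aq NH4Cl; crude 5, cat. CF3CO2H, toluene, rt
Reagents that add atoms: none
Why: Claisen-type C-acylation of the kinetic lithium dienolate 4 (the second equivalent deprotonates the more acidic product), then acid-catalysed 6-endo addition–elimination of the enol oxygen onto the β-methoxy enone with loss of methanol; this is a known two-stage route to 2-substituted 4-pyranones.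

Step 3
Reactants: 6 2-[3,4-bis(benzyloxy)phenyl]-4H-pyran-4-one; 7 3,4-dimethoxycyclobut-3-ene-1,2-dione (dimethyl squarate)
Product: 10 4-{6-[3,4-bis(benzyloxy)phenyl]-4-oxo-4H-pyran-2-yl}-2,3,4-trimethoxycyclobut-2-en-1-one (racemic), via lithiated pyranone 8 (not isolated), via lithium alkoxide 9 (not isolated)
Conditions: 2,2,6,6-tetramethylpiperidine, n-BuLi, THF, −78 °C; 6, −78 °C, 10 min; cannulate into 7, THF, −78 °C; MeOTf, −78 to −20 °C
Reagents that add atoms: methyl trifluoromethanesulfonate, COS(=O)(=O)C(F)(F)F
Why: Kinetic deprotonation by the hindered lithium amide takes the only vinylic C–H next to the ring oxygen of 6 (inductive acidification and lithium coordination by O1, as in the C2 lithiation of chromones); vinyllithium 8 adds 1,2 to one of the two equivalent carbonyl groups of 7, and alkoxide 9 is O-methylated in the same flask (Williamson-type alkylation). The new quaternary center forms as a racemate, which does not matter because step 4 destroys it.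

Step 4
Reactants: 10 4-{6-[3,4-bis(benzyloxy)phenyl]-4-oxo-4H-pyran-2-yl}-2,3,4-trimethoxycyclobut-2-en-1-one
Product: 13 2-[3,4-bis(benzyloxy)phenyl]-5-hydroxy-6,7,8-trimethoxy-4H-chromen-4-one, via dienylketene 11 (not isolated), via cyclohexadienone 12 (not isolated)
Conditions: toluene (degassed, 0.02 M), 110 °C, Ar
Reagents that add atoms: none
Why: Heating opens the C1–C4 bond of cyclobutenone 10 by conrotatory 4π electrocyclic ring opening to dienylketene 11; the C4 methoxy donor rotates outward (torquoselectivity), which places the pyranonyl group inward, cis to the ketene. A thermal disrotatory 6π electrocyclization of the ketene C=C, the C(OMe)=C(OMe) bond and the pyranone C5=C6 bond then joins the ketene carbon to pyranone C5; this closes the six-membered carbocycle (ring A, bond C5–C4a of the flavone) as cyclohexadienone 12, and enolisation of its C4a–H makes ring A aromatic and gives phenol 13. The closest known reaction type is the Moore rearrangement, the thermal ring expansion of squarate-derived 4-alkenyl- and 4-heteroaryl-4-alkoxycyclobutenones to protected hydroquinones. No stereocenter is formed, and the racemic center of 10 is erased. The selectivity needed is regiochemical and is fixed by connectivity: the only carbon next to the point of attachment other than the ring oxygen is C5, and it is the nucleophilic β-carbon of the enol ether O1–C6=C5, matched to the electrophilic ketene carbon. A ketene formed by the wrong rotation cannot be trapped, because no free hydroxyl group is present, and should revert to 10, so the system funnels toward 13. All six substituents of ring A arrive in their final positions: the C6 and C7 methoxy groups from 7, the C8 methoxy group from the methylated carbinol and the C5 hydroxyl from the ketene carbonyl, held by a hydrogen bond to the C4 carbonyl.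

Step 5
Reactants: 13 2-[3,4-bis(benzyloxy)phenyl]-5-hydroxy-6,7,8-trimethoxy-4H-chromen-4-one
Product: 14 2-[3,4-bis(benzyloxy)phenyl]-5,6,7,8-tetramethoxy-4H-chromen-4-one
Conditions: Me2SO4, K2CO3, acetone, reflux
Reagents that add atoms: dimethyl sulfate, COS(=O)(=O)OC
Why: Williamson O-methylation; prolonged reflux with excess carbonate overcomes the C5–OH to C4=O hydrogen bond, and no other acidic or nucleophilic site is present.

Step 6
Reactants: 14 2-[3,4-bis(benzyloxy)phenyl]-5,6,7,8-tetramethoxy-4H-chromen-4-one
Product: 15 2-(3,4-dihydroxyphenyl)-5,6,7,8-tetramethoxy-4H-chromen-4-one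
Conditions: H2 (1 atm), 10% Pd/C, EtOAc/MeOH, rt
Reagents that add atoms: none
Why: Catalytic hydrogenolysis of the two benzylic C–O bonds; aryl methyl ethers are inert, and the C2=C3 bond of a flavone, part of a vinylogous ester conjugated with ring B, should be reduced far more slowly than benzyl ethers are cleaved under these conditions.

## Compound list

1 | 3,4-bis(benzyloxy)benzoic acid | OC(=O)c1ccc(OCc2ccccc2)c(OCc2ccccc2)c1 | starting material
2 | 3,4-bis(benzyloxy)benzoyl chloride | ClC(=O)c1ccc(OCc2ccccc2)c(OCc2ccccc2)c1 | intermediate
3 | (E)-4-methoxybut-3-en-2-one | CC(=O)/C=C/OC | starting material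
4 | lithium (E)-4-methoxybuta-1,3-dien-2-olate | [Li]OC(=C)/C=C/OC | intermediate
5 | (E)-1-[3,4-bis(benzyloxy)phenyl]-5-methoxypent-4-ene-1,3-dione | CO/C=C/C(=O)CC(=O)c1ccc(OCc2ccccc2)c(OCc2ccccc2)c1 | intermediate
6 | 2-[3,4-bis(benzyloxy)phenyl]-4H-pyran-4-one | O=c1ccoc(-c2ccc(OCc3ccccc3)c(OCc3ccccc3)c2)c1 | intermediate
7 | 3,4-dimethoxycyclobut-3-ene-1,2-dione (dimethyl squarate) | COC1=C(OC)C(=O)C1=O | starting material
8 | {6-[3,4-bis(benzyloxy)phenyl]-4-oxo-4H-pyran-2-yl}lithium | [Li]c1cc(=O)cc(-c2ccc(OCc3ccccc3)c(OCc3ccccc3)c2)o1 | intermediate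
9 | lithium 1-{6-[3,4-bis(benzyloxy)phenyl]-4-oxo-4H-pyran-2-yl}-2,3-dimethoxy-4-oxocyclobut-2-en-1-olate (racemic) | [Li]OC1(c2cc(=O)cc(-c3ccc(OCc4ccccc4)c(OCc4ccccc4)c3)o2)C(OC)=C(OC)C1=O | intermediate
10 | 4-{6-[3,4-bis(benzyloxy)phenyl]-4-oxo-4H-pyran-2-yl}-2,3,4-trimethoxycyclobut-2-en-1-one (racemic) | COC1=C(OC)C(OC)(c2cc(=O)cc(-c3ccc(OCc4ccccc4)c(OCc4ccccc4)c3)o2)C1=O | intermediate
11 | (3Z)-4-{6-[3,4-bis(benzyloxy)phenyl]-4-oxo-4H-pyran-2-yl}-2,3,4-trimethoxybuta-1,3-dien-1-one | O=C=C(OC)/C(OC)=C(\c1cc(=O)cc(-c2ccc(OCc3ccccc3)c(OCc3ccccc3)c2)o1)OC | intermediate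
12 | 2-[3,4-bis(benzyloxy)phenyl]-6,7,8-trimethoxy-4aH-chromene-4,5-dione (racemic) | O=C1C(OC)=C(OC)C(OC)=C2OC(-c3ccc(OCc4ccccc4)c(OCc4ccccc4)c3)=CC(=O)C12 | intermediate
13 | 2-[3,4-bis(benzyloxy)phenyl]-5-hydroxy-6,7,8-trimethoxy-4H-chromen-4-one | COc1c(OC)c(O)c2c(=O)cc(-c3ccc(OCc4ccccc4)c(OCc4ccccc4)c3)oc2c1OC | intermediate
14 | 2-[3,4-bis(benzyloxy)phenyl]-5,6,7,8-tetramethoxy-4H-chromen-4-one | COc1c(OC)c(OC)c2c(=O)cc(-c3ccc(OCc4ccccc4)c(OCc4ccccc4)c3)oc2c1OC | intermediate
15 | 2-(3,4-dihydroxyphenyl)-5,6,7,8-tetramethoxy-4H-chromen-4-one | COc1c(OC)c(OC)c2c(=O)cc(-c3ccc(O)c(O)c3)oc2c1OC | target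

## Step count and risks

Total step count: 6. Longest linear sequence: 6 steps (1 to 15).

Step 4 (key step). Dienylketene 11 may be lost to paths other than the 6π closure: addition of adventitious nucleophiles, ketene dimerisation or polymerisation. The pyranone C5=C6 bond, which has some aromatic stabilisation, may also engage too slowly, so that ring A does not form cleanly. The fallback sets out from 2 and returns at 14 by classical ring C chemistry. Acid chloride 2 would acylate 1-(2-hydroxy-3,4,5,6-tetramethoxyphenyl)ethan-1-one F1 (bought or made separately; pyridine, DMAP) to give 2-acetyl-3,4,5,6-tetramethoxyphenyl 3,4-bis(benzyloxy)benzoate F2. A Baker–Venkataraman rearrangement (KOH, pyridine, 50 °C) would give 1-[3,4-bis(benzyloxy)phenyl]-3-(2-hydroxy-3,4,5,6-tetramethoxyphenyl)propane-1,3-dione F3. Cyclodehydration (AcOH, cat. H2SO4, 60 °C) would give 14.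

Step 3. The lithiated pyranone 8 may add to unreacted 6 or open its ring before it meets 7. Deprotonation at C3 or C5 may compete with C6. Methyl triflate may also alkylate the pyranone carbonyl oxygen instead of the hindered alkoxide. The fallback sets out from 3 (with 2 and 7) and returns at 14. It replaces deprotonation by halogen–metal exchange and uses the other regiochemical mode of the same annulation. Iodination of 3 at its α-carbon (N-iodosuccinimide, CH2Cl2) would give (Z)-3-iodo-4-methoxybut-3-en-2-one F4. Enolate acylation with 2 and acid cyclisation under the conditions of step 2 would give 2-[3,4-bis(benzyloxy)phenyl]-5-iodo-4H-pyran-4-one F5, with the halogen in a defined position. Iodine–magnesium exchange (iPrMgCl·LiCl, THF, −78 °C), addition to 7 and O-methylation would give 4-{6-[3,4-bis(benzyloxy)phenyl]-4-oxo-4H-pyran-3-yl}-2,3,4-trimethoxycyclobut-2-en-1-one F6. Thermolysis as in step 4, now closing onto the pyranone carbon next to the ring oxygen, would give 2-[3,4-bis(benzyloxy)phenyl]-8-hydroxy-5,6,7-trimethoxy-4H-chromen-4-one F7. Methylation under the conditions of step 5 would give 14.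

Step 2. O-acylation or double acylation of dienolate 4, or base-induced oligomerisation of 3, may lower the amount of diketone 5, and the cyclisation may stall before methanol is lost. The fallback sets out from 2 and returns at 6 by a cycloaddition route. Reduction of 2 (LiAlH(OtBu)3, THF, −78 °C) would give 3,4-bis(benzyloxy)benzaldehyde F8. A hetero-Diels–Alder reaction with 1-methoxy-3-(trimethylsilyloxy)buta-1,3-diene (ZnCl2, THF; then CF3CO2H) would give racemic 2-[3,4-bis(benzyloxy)phenyl]-2,3-dihydro-4H-pyran-4-one F9. Dehydrogenation (DDQ, dioxane, reflux) would give 6.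

Step 6. Reduction of the C2=C3 bond may compete with debenzylation, or the catalyst may be deactivated before both benzyl groups are removed. The fallback sets out from 14 and ends at 15 without hydrogen: acidolytic debenzylation with CF3CO2H and thioanisole at rt, in which the benzyl cations are captured by the sulfide while the aryl methyl ethers stay intact. This fallback makes no new compound (entry F0).

## Further compounds

F1 | step 4 | 1-(2-hydroxy-3,4,5,6-tetramethoxyphenyl)ethan-1-one | CC(=O)c1c(O)c(OC)c(OC)c(OC)c1OC
F2 | step 4 | 2-acetyl-3,4,5,6-tetramethoxyphenyl 3,4-bis(benzyloxy)benzoate | CC(=O)c1c(OC(=O)c2ccc(OCc3ccccc3)c(OCc3ccccc3)c2)c(OC)c(OC)c(OC)c1OC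
F3 | step 4 | 1-[3,4-bis(benzyloxy)phenyl]-3-(2-hydroxy-3,4,5,6-tetramethoxyphenyl)propane-1,3-dione | O=C(CC(=O)c1c(O)c(OC)c(OC)c(OC)c1OC)c1ccc(OCc2ccccc2)c(OCc2ccccc2)c1
F4 | step 3 | (Z)-3-iodo-4-methoxybut-3-en-2-one | CC(=O)/C(I)=C/OC
F5 | step 3 | 2-[3,4-bis(benzyloxy)phenyl]-5-iodo-4H-pyran-4-one | O=c1cc(-c2ccc(OCc3ccccc3)c(OCc3ccccc3)c2)occ1I
F6 | step 3 | 4-{6-[3,4-bis(benzyloxy)phenyl]-4-oxo-4H-pyran-3-yl}-2,3,4-trimethoxycyclobut-2-en-1-one (racemic) | COC1=C(OC)C(OC)(c2coc(-c3ccc(OCc4ccccc4)c(OCc4ccccc4)c3)cc2=O)C1=O
F7 | step 3 | 2-[3,4-bis(benzyloxy)phenyl]-8-hydroxy-5,6,7-trimethoxy-4H-chromen-4-one | COc1c(OC)c(OC)c2c(=O)cc(-c3ccc(OCc4ccccc4)c(OCc4ccccc4)c3)oc2c1O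
F8 | step 2 | 3,4-bis(benzyloxy)benzaldehyde | O=Cc1ccc(OCc2ccccc2)c(OCc2ccccc2)c1
F9 | step 2 | 2-[3,4-bis(benzyloxy)phenyl]-2,3-dihydro-4H-pyran-4-one (racemic) | O=C1C=COC(c2ccc(OCc3ccccc3)c(OCc3ccccc3)c2)C1
F0 | step 6 | none | none
A1 | alternative 1 | 1-(2-hydroxy-3,4,5,6-tetramethoxyphenyl)ethan-1-one | CC(=O)c1c(O)c(OC)c(OC)c(OC)c1OC
A2 | alternative 1 | 1-[3,4-bis(benzyloxy)phenyl]-3-(2-hydroxy-3,4,5,6-tetramethoxyphenyl)propane-1,3-dione | O=C(CC(=O)c1c(O)c(OC)c(OC)c(OC)c1OC)c1ccc(OCc2ccccc2)c(OCc2ccccc2)c1
A3 | alternative 2 | 2-iodo-3,4,5,6-tetramethoxyphenol | COc1c(O)c(I)c(OC)c(OC)c1OC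
A4 | alternative 2 | 1,2-bis(benzyloxy)-4-ethynylbenzene | C#Cc1ccc(OCc2ccccc2)c(OCc2ccccc2)c1
A5 | alternative 2 | 3-[3,4-bis(benzyloxy)phenyl]-1-(2-hydroxy-3,4,5,6-tetramethoxyphenyl)prop-2-yn-1-one | O=C(C#Cc1ccc(OCc2ccccc2)c(OCc2ccccc2)c1)c1c(O)c(OC)c(OC)c(OC)c1OC
A6 | alternative 3 | S-ethyl (E)-9-[3,4-bis(benzyloxy)phenyl]-3,5,7-trioxonon-8-enethioate | CCSC(=O)CC(=O)CC(=O)CC(=O)/C=C/c1ccc(OCc2ccccc2)c(OCc2ccccc2)c1
A7 | alternative 3 | (E)-3-[3,4-bis(benzyloxy)phenyl]-1-(2,4,6-trihydroxyphenyl)prop-2-en-1-one | O=C(/C=C/c1ccc(OCc2ccccc2)c(OCc2ccccc2)c1)c1c(O)cc(O)cc1O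
A8 | alternative 3 | 2-[3,4-bis(benzyloxy)phenyl]-5,7-dihydroxy-4H-chromen-4-one | O=c1cc(-c2ccc(OCc3ccccc3)c(OCc3ccccc3)c2)oc2cc(O)cc(O)c12
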